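The readings were generated by integration on assumed constants; the scatter is artificial.

Half of the starting material converted is the easy first entry in the ledger of the new flask, which is charged with 0.010 M of starting material and 10.0 mM of second substrate.

| flask | starting material | second substrate | enzyme | remark |
|---|---|---|---|---|
| summer | 0.0067 M | 10 mM | 0.95 µM | run made earlier |
| noon | 0.015 M | 10 mM | 0.95 µM | run made earlier |
| dusk | 0.010 M | 10 mM | 1.9 µM | run made earlier |
| flask | 0.010 M | 10.0 mM | 0.95 µM |  |

| run | time / min | target / % | starting material / % |
|---|---|---|---|
| summer | 8.00 | 20.1 | 79.7 |
| summer | 15.0 | 34.5 | 65.4 |
| summer | 25.0 | 49.6 | 50.4 |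
| summer | 30.0 | 56.3 | 43.3 |
| summer | 40.0 | 66.5 | 34.4 |
| summer | 50.0 | 74.6 | 26.2 |
| noon | 4.00 | 6.6 | 94.1 |
| noon | 6.00 | 8.6 | 91.5 |
| noon | 10.0 | 14.4 | 86.7 |
| noon | 20.0 | 23.4 | 76.5 |
| noon | 30.0 | 31.6 | 68.9 |
| noon | 50.0 | 42.3 | 58.5 |
| dusk | 4.00 | 15.0 | 83.2 |
| dusk | 8.00 | 28.5 | 71.3 |
| dusk | 15.0 | 45.1 | 54.7 |
| dusk | 25.0 | 61.2 | 39.8 |
| dusk | 50.0 | 79.9 | 20.1 |

(each reading ± 0.5 percentage points)

- percentages count the starting material that a species holds: one spent catalyst counts as two
- on the list of suspects stand: ternary complex -> enzyme + target; starting material + ternary complex -> spent catalyst; starting material + enzyme <-> starting complex; second substrate + starting complex <-> ternary complex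
- no earlier run changes the charge of second substrate; that part of a forecast is a guess

- apparent order in second substrate when 50% of the starting material are converted (percent change of the rate of making target for one percent more second substrate charged)
- apparent order in enzyme when 50% of the starting material are converted (percent change of the rate of making target for one percent more enzyme charged)

On the suspected round, each target costs one starting material and one second substrate, so the equal charges make both the limiting reagent. At the moment asked about, 5.00 mM of starting material stands as target and 5.00 mM stands as starting material. The catalyst entry is small: the enzyme charge is 0.00950% of the starting material charge, or 0.0190% if wholly spent, with one spent catalyst counted as two. The summer run agrees, with 49.6% of target beside 50.4% of starting material at 25.0 min.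

The second substrate has the same debit, so [second substrate] is 5.00 mM. At fixed conversion that debit stays the same when the charge rises, so extra charge lands wholly on what is left. The charge divided by [second substrate] at that moment, the leverage 2.00, therefore multiplies the local order in [second substrate] to give the order in the charge. With one second substrate bound per turn, the local order runs from nought to one, so the charged order runs from nought to 2.00. No earlier run varies that charge, so the local order remains a guess.

The forecast gives 1.4 in second substrate and 1.25 in enzyme, and says of the first: “This is extrapolated”.

The flask gives 1.7 in second substrate and 1.2 in enzyme.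

    ternary complex → enzyme + target (k = 12.0 /s)
    starting material + ternary complex → spent catalyst (k = 0.0540 /M/s)
    starting material + enzyme ⇌ starting complex (K = 120 /M, k = 27000 /M/s)
    second substrate + starting complex ⇌ ternary complex (K = 120 /M, k = 4200 /M/s)

Divided by the leverage, the 1.7 of this flask is a local order of 0.850. Ternary complex falls back to second substrate and starting complex at 35.0 /s, faster than it goes on to enzyme and target at 12 /s, and part of that local order comes from this reverse step. The run without the reverse step gives a charged order of 1.2, which the same leverage turns into a local order of 0.584.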